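Assumption: the SMILES is read literally as (5S,8R,9R,10S), i.e. H‑5 cis to the C‑10 methyl (a cis‑fused decalin, the C‑5 epimer of the trans‑fused natural ketol), and the route is built for exactly that isomer. Numbering used below: C3 = ketone, C4 = CMe2, C5/C10 = ring fusion, C8 = carbinol, C9 carries the chain.

**Retrosynthetic overview**
- Ring A is closed last: the C3–C4 bond comes from an NHC‑generated acyl anion (Breslow intermediate of a C3 aldehyde) adding to the internal carbon of a C5 isopropenyl group, which delivers the ketone and the gem‑dimethyl carbon in one step.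
- The seco‑aldehyde comes from an allyl group (aldehyde‑selective Wacker); the C9–C11 bond comes from a C9 radical adding to a C16 diene made from farnesol.
- Ring B is the ring of (S)‑carvone and is present from the start: C5 is carvone's stereocentre, the C8–OH comes from enolate hydroxylation, and the C10 quaternary centre comes from allylation then methylation.
- The cis ring fusion is fixed at C10 (allyl cis to isopropenyl), long before ring A exists.

**Route**

Step 1
Reactants: 1 (S)-(+)-carvone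
Product: 3 (2R,5S)-2-hydroxy-2-methyl-5-(prop-1-en-2-yl)cyclohexan-1-one, via lithium enolate 2 (not isolated)
Conditions: L‑Selectride, THF, −78 °C; then 2‑(phenylsulfonyl)‑3‑phenyloxaziridine, −78 → −40 °C; H2O
Reagents that add atoms: 2-(benzenesulfonyl)-3-phenyloxaziridine, O=S(=O)(c1ccccc1)N1OC1c1ccccc1
Why: 1,4‑hydride reduction gives the tetrasubstituted enolate regiospecifically, and Davis α‑hydroxylation occurs by axial attack on the half‑chair with equatorial isopropenyl (the same facial sense as alkylations of the dihydrocarvone enolate), so the tertiary OH (C8) ends up cis to the isopropenyl group (2R).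

Step 2
Reactants: 3 (2R,5S)-2-hydroxy-2-methyl-5-(prop-1-en-2-yl)cyclohexan-1-one
Product: 5 (2R,5S,6RS)-2-hydroxy-2-methyl-6-(prop-2-en-1-yl)-5-(prop-1-en-2-yl)cyclohexan-1-one, via dilithio dianion 4 (not isolated)
Conditions: LDA (2.2 equiv), THF, −78 → −40 °C; allyl bromide, −78 → 0 °C; H2O
Reagents that add atoms: allyl bromide, C=CCBr
Why: Dianion enolate alkylation; the ketol can enolise only towards C6 because the other α‑carbon is quaternary, and the new centre need not be controlled because step 3 erases it.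

Step 3
Reactants: 5 (2R,5S,6RS)-2-hydroxy-2-methyl-6-(prop-2-en-1-yl)-5-(prop-1-en-2-yl)cyclohexan-1-one
Product: 8 (2R,5R,6S)-2,6-dimethyl-6-(prop-2-en-1-yl)-5-(prop-1-en-2-yl)-2-[(triethylsilyl)oxy]cyclohexan-1-one, via dilithio dianion 6 (not isolated), via lithium alkoxide 7 (not isolated)
Conditions: LDA (2.2 equiv), THF–DMPU, −78 → −30 °C; MeI (1.1 equiv), −78 °C; then TESOTf, −78 → 0 °C
Reagents that add atoms: iodomethane, CI; triethylsilyl trifluoromethanesulfonate, CC[Si](CC)(CC)OS(=O)(=O)C(F)(F)F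
Why: Enolate alkylation; in the Li‑chelated alkoxide–enolate half‑chair the isopropenyl group is pseudoaxial (A1,2 strain with the allyl group), so MeI enters axially anti to it (the precedented sense for 6‑substituted carvone enolates), giving 6S with allyl cis to isopropenyl (the future cis fusion); the alkoxide is then silylated in the flask, because a free C8–OH would later add to the isopropenyl group (cineole‑type ether).

Step 4
Reactants: 8 (2R,5R,6S)-2,6-dimethyl-6-(prop-2-en-1-yl)-5-(prop-1-en-2-yl)-2-[(triethylsilyl)oxy]cyclohexan-1-one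
Product: 9 (1RS,2R,5R,6S)-2,6-dimethyl-6-(prop-2-en-1-yl)-5-(prop-1-en-2-yl)-2-[(triethylsilyl)oxy]cyclohexan-1-ol
Conditions: LiAlH4, THF, 0 °C → rt; aqueous work‑up
Reagents that add atoms: none
Why: Hydride reduction; the small hydride reaches the doubly neopentylic ketone, isolated alkenes and the silyl ether are untouched, and the carbinol configuration is irrelevant because C9 becomes a radical.

Step 5
Reactants: 9 (1RS,2R,5R,6S)-2,6-dimethyl-6-(prop-2-en-1-yl)-5-(prop-1-en-2-yl)-2-[(triethylsilyl)oxy]cyclohexan-1-ol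
Product: 10 O-[(1RS,2R,5R,6S)-2,6-dimethyl-6-(prop-2-en-1-yl)-5-(prop-1-en-2-yl)-2-[(triethylsilyl)oxy]cyclohexyl] 1H-imidazole-1-carbothioate
Conditions: 1,1′‑thiocarbonyldiimidazole, DMAP (cat.), toluene, 100 °C
Reagents that add atoms: 1,1'-thiocarbonyldiimidazole, S=C(n1ccnc1)n1ccnc1
Why: Thioacylation to a Barton–McCombie radical precursor under neutral conditions, which avoids alkoxide‑induced silyl migration between the vicinal oxygens.

Step 6
Reactants: 11 (2E,6E)-farnesol
Product: 12 (2E,6E)-farnesal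
Conditions: MnO2, CH2Cl2, rt
Reagents that add atoms: none
Why: Chemoselective allylic alcohol oxidation that leaves the alkene geometry intact.

Step 7
Reactants: 12 (2E,6E)-farnesal
Product: 13 (3E,7E)-4,8,12-trimethyltrideca-1,3,7,11-tetraene
Conditions: Ph3PCH3Br, KOtBu, THF, 0 °C → rt
Reagents that add atoms: methyltriphenylphosphonium bromide, C[P+](c1ccccc1)(c1ccccc1)c1ccccc1.[Br-]
Why: Wittig methylenation of the enal gives the terminal 1,3‑diene without touching the existing E alkenes.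

Step 8
Reactants: 10 O-[(1RS,2R,5R,6S)-2,6-dimethyl-6-(prop-2-en-1-yl)-5-(prop-1-en-2-yl)-2-[(triethylsilyl)oxy]cyclohexyl] 1H-imidazole-1-carbothioate; 13 (3E,7E)-4,8,12-trimethyltrideca-1,3,7,11-tetraene
Product: 14 triethyl{[(1R,2R,3S,4R)-1,3-dimethyl-3-(prop-2-en-1-yl)-4-(prop-1-en-2-yl)-2-[(3E,7E)-4,8,12-trimethyltrideca-3,7,11-trien-1-yl]cyclohexyl]oxy}silane
Conditions: (TMS)3SiH, AIBN (cat.), 13 (5 equiv), PhH, 80 °C
Reagents that add atoms: none
Why: Proposed new method: Barton–McCombie fragmentation gives the secondary C9 radical, which adds Giese‑style to the unsubstituted terminus of the diene, and the allyl radical then takes H from the bulky silane at its less substituted end to give the E trisubstituted alkene; in the chair with equatorial isopropenyl the radical reacts axially, anti to the axial OTES (C8) and axial allyl (C10), so the chain is trans to the C8 oxygen and cis to both methyls (2R); closest known chemistry is deoxygenative Giese addition and radical hydroalkylation of 1,3‑dienes.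

Step 9
Reactants: 14 triethyl{[(1R,2R,3S,4R)-1,3-dimethyl-3-(prop-2-en-1-yl)-4-(prop-1-en-2-yl)-2-[(3E,7E)-4,8,12-trimethyltrideca-3,7,11-trien-1-yl]cyclohexyl]oxy}silane
Product: 15 3-{(1S,2R,3R,6R)-1,3-dimethyl-6-(prop-1-en-2-yl)-3-[(triethylsilyl)oxy]-2-[(3E,7E)-4,8,12-trimethyltrideca-3,7,11-trien-1-yl]cyclohexyl}propanal
Conditions: PdCl2(PhCN)2, CuCl2·2H2O, AgNO2 (all cat.), O2 (1 atm), t‑BuOH/MeNO2, rt
Reagents that add atoms: dioxygen, O=O
Why: Aldehyde‑selective (anti‑Markovnikov) nitrite‑modified Wacker oxidation; only the monosubstituted allyl alkene reacts, since 1,1‑di‑ and trisubstituted alkenes are inert under Wacker conditions.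

Step 10
Reactants: 15 3-{(1S,2R,3R,6R)-1,3-dimethyl-6-(prop-1-en-2-yl)-3-[(triethylsilyl)oxy]-2-[(3E,7E)-4,8,12-trimethyltrideca-3,7,11-trien-1-yl]cyclohexyl}propanal
Product: 17 (4aS,5R,6R,8aS)-6-hydroxy-1,1,4a,6-tetramethyl-5-[(3E,7E)-4,8,12-trimethyltrideca-3,7,11-trien-1-yl]octahydronaphthalen-2(1H)-one, via silyl ether 16 (not isolated)
Conditions: N‑mesityl cycloheptathiazolium perchlorate (20 mol %), DBU (40 mol %), 1,4‑dioxane (0.02 M), 120 °C; then TBAF, THF, rt
Reagents that add atoms: none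
Why: Proposed new method: the thiazolylidene converts the aliphatic aldehyde into a Breslow intermediate (acyl anion equivalent) that bonds to the internal isopropenyl carbon with proton transfer to its CH2 terminus (ene‑like 6‑exo hydroacylation), forming C3–C4, the ketone and the gem‑dimethyl group at once; no stereocentre is created and the cis fusion follows from step 3; the closest known reaction is the NHC‑catalysed intramolecular hydroacylation of unactivated 1,1‑disubstituted alkenes by aryl aldehydes to α‑quaternary six‑ring ketones; fluoride then removes the TES group.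

**Compound list**
1 | (S)-(+)-carvone, (5S)-2-methyl-5-(prop-1-en-2-yl)cyclohex-2-en-1-one | CC1=CC[C@@H](CC1=O)C(C)=C | starting material
2 | lithium (5S)-2-methyl-5-(prop-1-en-2-yl)cyclohex-1-en-1-olate | [Li]OC1=C(C)CC[C@H](C(C)=C)C1 | intermediate
3 | (2R,5S)-2-hydroxy-2-methyl-5-(prop-1-en-2-yl)cyclohexan-1-one (OH cis to isopropenyl) | O=C1C[C@@H](C(C)=C)CC[C@@]1(C)O | intermediate
4 | dilithium alkoxide–enolate of 3 (enolate towards C6) | [Li]OC1=C[C@@H](C(C)=C)CC[C@@]1(C)O[Li] | intermediate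
5 | (2R,5S,6RS)-2-hydroxy-2-methyl-6-(prop-2-en-1-yl)-5-(prop-1-en-2-yl)cyclohexan-1-one | O=C1C(CC=C)[C@@H](C(C)=C)CC[C@@]1(C)O | intermediate
6 | dilithium alkoxide–enolate of 5 | [Li]OC1=C(CC=C)[C@@H](C(C)=C)CC[C@@]1(C)O[Li] | intermediate
7 | lithium alkoxide of (2R,5R,6S)-2-hydroxy-2,6-dimethyl-6-(prop-2-en-1-yl)-5-(prop-1-en-2-yl)cyclohexan-1-one | O=C1[C@@](C)(CC=C)[C@@H](C(C)=C)CC[C@@]1(C)O[Li] | intermediate
8 | (2R,5R,6S)-2,6-dimethyl-6-(prop-2-en-1-yl)-5-(prop-1-en-2-yl)-2-[(triethylsilyl)oxy]cyclohexan-1-one (methyl trans, allyl cis to isopropenyl) | O=C1[C@@](C)(CC=C)[C@@H](C(C)=C)CC[C@@]1(C)O[Si](CC)(CC)CC | intermediate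
9 | (1RS,2R,5R,6S)-2,6-dimethyl-6-(prop-2-en-1-yl)-5-(prop-1-en-2-yl)-2-[(triethylsilyl)oxy]cyclohexan-1-ol | OC1[C@@](C)(CC=C)[C@@H](C(C)=C)CC[C@@]1(C)O[Si](CC)(CC)CC | intermediate
10 | O-[(1RS,2R,5R,6S)-2,6-dimethyl-6-(prop-2-en-1-yl)-5-(prop-1-en-2-yl)-2-[(triethylsilyl)oxy]cyclohexyl] 1H-imidazole-1-carbothioate | S=C(OC1[C@@](C)(CC=C)[C@@H](C(C)=C)CC[C@@]1(C)O[Si](CC)(CC)CC)n1ccnc1 | intermediate
11 | (2E,6E)-farnesol | CC(C)=CCC/C(C)=C/CC/C(C)=C/CO | starting material
12 | (2E,6E)-farnesal | CC(C)=CCC/C(C)=C/CC/C(C)=C/C=O | intermediate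
13 | (3E,7E)-4,8,12-trimethyltrideca-1,3,7,11-tetraene | CC(C)=CCC/C(C)=C/CC/C(C)=C/C=C | intermediate
14 | triethyl{[(1R,2R,3S,4R)-1,3-dimethyl-3-(prop-2-en-1-yl)-4-(prop-1-en-2-yl)-2-[(3E,7E)-4,8,12-trimethyltrideca-3,7,11-trien-1-yl]cyclohexyl]oxy}silane | CC(C)=CCC/C(C)=C/CC/C(C)=C/CC[C@@H]1[C@@](C)(CC=C)[C@@H](C(C)=C)CC[C@@]1(C)O[Si](CC)(CC)CC | intermediate
15 | 3-{(1S,2R,3R,6R)-1,3-dimethyl-6-(prop-1-en-2-yl)-3-[(triethylsilyl)oxy]-2-[(3E,7E)-4,8,12-trimethyltrideca-3,7,11-trien-1-yl]cyclohexyl}propanal | CC(C)=CCC/C(C)=C/CC/C(C)=C/CC[C@@H]1[C@@](C)(CCC=O)[C@@H](C(C)=C)CC[C@@]1(C)O[Si](CC)(CC)CC | intermediate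
16 | (4aS,5R,6R,8aS)-1,1,4a,6-tetramethyl-6-[(triethylsilyl)oxy]-5-[(3E,7E)-4,8,12-trimethyltrideca-3,7,11-trien-1-yl]octahydronaphthalen-2(1H)-one (cis-fused) | CC(C)=CCC/C(C)=C/CC/C(C)=C/CC[C@@H]1[C@@]2(C)CCC(=O)C(C)(C)[C@H]2CC[C@@]1(C)O[Si](CC)(CC)CC | intermediate
17 | (4aS,5R,6R,8aS)-6-hydroxy-1,1,4a,6-tetramethyl-5-[(3E,7E)-4,8,12-trimethyltrideca-3,7,11-trien-1-yl]octahydronaphthalen-2(1H)-one (IN0671; 5β‑H, 10β‑Me, 9β‑chain, 8α‑OH) | CC(C)=CCC/C(C)=C/CC/C(C)=C/CC[C@@H]1[C@@]2(C)CCC(=O)C(C)(C)[C@H]2CC[C@@]1(C)O | target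

**Totals**
Total step count: 10. Longest linear sequence: 8 (steps 1–5, 8–10).

**Three steps most likely to fail**

Step 10 (hydroacylation with an aliphatic Breslow intermediate; aldol self‑condensation and a too‑unreactive alkene are the dangers). The fallback sets out from 15 and comes back at 16. It gives up the acyl anion and uses a hydrogen‑atom‑transfer radical closure instead: Fe(acac)3 and PhSiH3 in EtOH at 60 °C turn the isopropenyl group into the tertiary C4 radical, which closes 6‑exo onto the aldehyde carbonyl to give (2RS,4aS,5R,6R,8aS)-1,1,4a,6-tetramethyl-6-[(triethylsilyl)oxy]-5-[(3E,7E)-4,8,12-trimethyltrideca-3,7,11-trien-1-yl]decahydronaphthalen-2-ol F1. Dess–Martin oxidation of F1 gives 16, which is desilylated as in step 10. The 1,1‑disubstituted alkene is the fastest hydrogen‑atom acceptor, but the trisubstituted chain alkenes are at risk, so the silane is added in portions.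

Step 8 (intermolecular capture of a very hindered radical by a valuable diene, plus regiochemistry of the allyl‑radical quench). The fallback sets out from 10 and comes back at 14. The same C9 radical is trapped by cheap vinylboronic acid pinacol ester in large excess ((TMS)3SiH, AIBN), which gives triethyl{[(1R,2R,3S,4R)-1,3-dimethyl-3-(prop-2-en-1-yl)-4-(prop-1-en-2-yl)-2-[2-(4,4,5,5-tetramethyl-1,3,2-dioxaborolan-2-yl)ethyl]cyclohexyl]oxy}silane F2 with the same facial sense. Separately, geranyl bromide and propargylmagnesium bromide (CuI) give (5E)-6,10-dimethylundeca-5,9-dien-1-yne F3. Zirconium‑catalysed carboalumination (Me3Al, Cp2ZrCl2) gives dimethyl[(1E,5E)-2,6,10-trimethylundeca-1,5,9-trien-1-yl]alumane F4, and iodine then gives (1E,5E)-1-iodo-2,6,10-trimethylundeca-1,5,9-triene F5. A B‑alkyl Suzuki coupling of F2 with F5 (Pd(OAc)2, RuPhos, K3PO4, toluene–water, 90 °C) makes the C12–C13 bond and gives 14 with the E alkene already defined.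

Step 3 (facial selectivity of the methylation that creates the quaternary centre; the 1,3‑related axial C2 methyl opposes the favoured trajectory).

Further compounds
F1 | step 10 | (2RS,4aS,5R,6R,8aS)-1,1,4a,6-tetramethyl-6-[(triethylsilyl)oxy]-5-[(3E,7E)-4,8,12-trimethyltrideca-3,7,11-trien-1-yl]decahydronaphthalen-2-ol | CC(C)=CCC/C(C)=C/CC/C(C)=C/CC[C@@H]1[C@@]2(C)CCC(O)C(C)(C)[C@H]2CC[C@@]1(C)O[Si](CC)(CC)CC
F2 | step 8 | triethyl{[(1R,2R,3S,4R)-1,3-dimethyl-3-(prop-2-en-1-yl)-4-(prop-1-en-2-yl)-2-[2-(4,4,5,5-tetramethyl-1,3,2-dioxaborolan-2-yl)ethyl]cyclohexyl]oxy}silane | CC1(C)OB(CC[C@@H]2[C@@](C)(CC=C)[C@@H](C(C)=C)CC[C@@]2(C)O[Si](CC)(CC)CC)OC1(C)C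
F3 | step 8 | (5E)-6,10-dimethylundeca-5,9-dien-1-yne | C#CCC/C=C(\C)CCC=C(C)C
F4 | step 8 | dimethyl[(1E,5E)-2,6,10-trimethylundeca-1,5,9-trien-1-yl]alumane | C[Al](C)/C=C(\C)CC/C=C(\C)CCC=C(C)C
F5 | step 8 | (1E,5E)-1-iodo-2,6,10-trimethylundeca-1,5,9-triene | I/C=C(\C)CC/C=C(\C)CCC=C(C)C
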